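**Retrosynthetic overview**
1. The target is an achiral, symmetric dibenzyl ether. Its central CH2–O–CH2 unit is cut last, on the free phenols, into a benzylic bromide and the alcohol made from it, because BBr3 would not spare a dibenzyl ether.
2. The strategy rests on the inner benzene ring of each half, which carries C1–CH2O, C2–CH2Ar, C3–Br, C4–OH, C5–OH and C6–H. Bridging the two benzylic carbons on C1 and C2 with one temporary oxygen turns the half into a 1-arylphthalan.
3. The phthalan is opened by a [2+2+2] disconnection into a 1,6-diyne ether and a symmetric alkyne. In the diyne, C1 and C2 are the inner alkyne carbons, C3–Br is a bromoalkyne terminus and C6–H is the free terminus. The symmetric alkyne supplies C4–C5 and bears two boryl groups as masked hydroxyls.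
4. Ring order: the outer ring is bought (vanillin). The dihydrofuran ring and the inner benzene ring close together in the key step. The dihydrofuran is then reopened by ionic reduction of its doubly benzylic C–O bond while the inner ring is still electron-poor. Boron-to-hydroxyl exchange, demethylation and ether closure follow.

Key step: step 6

Assumption: the target has no stereocentre and is achiral, so the request for one enantiomer does not apply. The single carbinol or ether centre carried from the Grignard addition to the ionic reduction is used as the racemate and is erased there.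

**Step 1**
Reactants: 1 vanillin (4-hydroxy-3-methoxybenzaldehyde)
Product: 3 2,3-dibromo-4-hydroxy-5-methoxybenzaldehyde (5,6-dibromovanillin), via 5-bromovanillin 2 (not isolated)
Conditions: Br2 (1.05 equiv), AcOH, rt; then Fe powder (5 mol %), Br2 (1.3 equiv), 60 °C
Reagents that add atoms: bromine, BrBr
Why: Electrophilic aromatic bromination, in which the phenol sends the first bromine to C5 and, under iron bromide catalysis, the second enters C6 (para to the methoxy group, the only position still activated), giving the substitution pattern of the outer ring.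

**Step 2**
Reactants: 3 2,3-dibromo-4-hydroxy-5-methoxybenzaldehyde
Product: 4 2,3-dibromo-4,5-dimethoxybenzaldehyde
Conditions: MeI (1.5 equiv), K2CO3 (1.5 equiv), DMF, rt
Reagents that add atoms: iodomethane, CI
Why: Williamson O-methylation of an acidic, flanked phenol with a small electrophile, under conditions to which the aldehyde and the aryl bromides are inert.

**Step 3**
Reactants: 4 2,3-dibromo-4,5-dimethoxybenzaldehyde; 5 ethynylmagnesium bromide
Product: 6 rac-1-(2,3-dibromo-4,5-dimethoxyphenyl)prop-2-yn-1-ol
Conditions: 5 (0.5 M in THF, 1.3 equiv), THF, 0 °C to rt; sat. aq. NH4Cl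
Reagents that add atoms: none
Why: 1,2-Addition of an alkynyl Grignard reagent, which does not undergo bromine–magnesium exchange with aryl bromides; the new carbinol centre is formed racemic on purpose because step 7 destroys it.

**Step 4**
Reactants: 6 rac-1-(2,3-dibromo-4,5-dimethoxyphenyl)prop-2-yn-1-ol
Product: 7 rac-3-bromo-1-(2,3-dibromo-4,5-dimethoxyphenyl)prop-2-yn-1-ol
Conditions: NBS (1.1 equiv), AgNO3 (10 mol %), acetone, rt, dark
Reagents that add atoms: N-bromosuccinimide, O=C1CCC(=O)N1Br
Why: Silver-catalysed bromination of a terminal alkyne through its silver acetylide, mild enough to leave the secondary alcohol and the dibromo-deactivated arene untouched.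

**Step 5**
Reactants: 7 rac-3-bromo-1-(2,3-dibromo-4,5-dimethoxyphenyl)prop-2-yn-1-ol; 8 propargyl alcohol
Product: 9 rac-3-bromo-1-(2,3-dibromo-4,5-dimethoxyphenyl)prop-2-ynyl propargyl ether
Conditions: 8 (5 equiv), anhydrous FeCl3 (10 mol %), MeCN, 50 °C
Reagents that add atoms: none
Why: Lewis-acid-catalysed direct propargylic substitution (SN1), in which the benzylic–propargylic cation, supported by the para-methoxy group, is captured at the carbinol carbon by excess primary alcohol under base-free conditions that cannot move the alkynyl bromine onto the other alkyne; the centre stays racemic.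

**Step 6**
Reactants: 9 rac-3-bromo-1-(2,3-dibromo-4,5-dimethoxyphenyl)prop-2-ynyl propargyl ether; 10 1,2-bis(pinacolatoboryl)ethyne
Product: 11 rac-7-bromo-1-(2,3-dibromo-4,5-dimethoxyphenyl)-5,6-bis(pinacolatoboryl)-1,3-dihydroisobenzofuran
Conditions: Cp*RuCl(cod) (10 mol %), 10 (3 equiv), ClCH2CH2Cl, 40 °C, Ar, 9 added by syringe pump over 6 h
Reagents that add atoms: none
Why: After loss of cod, the Cp*RuCl fragment binds both alkynes of 9 and couples them oxidatively to a bicyclic ruthenacycle, which makes the bond between the two inner alkyne carbons (inner-ring C1–C2, phthalan C3a–C7a) and so closes the five-membered dihydrofuran ring across the C–O–C tether. Alkyne 10 then adds to a ruthenium–carbon bond, the metallacycle expands, and reductive elimination makes C3–C4 and C5–C6 and closes the benzene ring as the formal [2+2+2] event. The closest known reaction type is the Cp*RuCl(cod)-catalysed cycloaddition of 1,6-diynes, including those with bromo- or iodoalkyne termini, with monoalkynes, together with the cyclotrimerisation of diynes with alkynylboronates. No stereocentre is created, and the racemic ether carbon of 9 passes unchanged into C1 of 11. There is no regiochemical choice, because 10 is symmetric and the bromine already sits on the diyne terminus next to the aryl-bearing carbon, which fixes Br at C7 beside a boron-bearing carbon. The step needs cross-reaction rather than dimerisation of 9 through its free terminal alkyne, and it needs intact C(sp)–Br and aryl C–Br bonds; the tether, the low stationary concentration of 9 against excess 10, and a Ru(II) catalyst that does not insert into carbon–halogen bonds should provide this.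

**Step 7**
Reactants: 11 rac-7-bromo-1-(2,3-dibromo-4,5-dimethoxyphenyl)-5,6-bis(pinacolatoboryl)-1,3-dihydroisobenzofuran
Product: 13 [3-bromo-2-(2,3-dibromo-4,5-dimethoxybenzyl)-4,5-bis(pinacolatoboryl)phenyl]methanol, via benzylic trifluoroacetate 12 (not isolated)
Conditions: Et3SiH (3 equiv), TFA–CH2Cl2 1:1, 0 °C to rt; then K2CO3 (cat.), MeOH, 0 °C
Reagents that add atoms: none
Why: Ionic hydrogenation of a benzhydryl-type ether, in which acid opens only the doubly benzylic C1–O bond (cation carried by the para-methoxy group of the outer ring) and Et3SiH reduces it to CH2, erasing the racemic centre, while the primary C3–O bond sits on a ring deactivated by bromine and two boryl groups and can neither ionise nor be over-reduced to methyl, which is why this step precedes boronate oxidation; the trifluoroacetate formed in TFA is removed by mild methanolysis.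

**Step 8**
Reactants: 13 [3-bromo-2-(2,3-dibromo-4,5-dimethoxybenzyl)-4,5-bis(pinacolatoboryl)phenyl]methanol
Product: 14 3-bromo-4-(2,3-dibromo-4,5-dimethoxybenzyl)-5-(hydroxymethyl)benzene-1,2-diol
Conditions: 30 % aq. H2O2 (6 equiv), NaHCO3, THF–H2O, 0 °C to rt, Ar; Na2S2O3, then pH 5
Reagents that add atoms: hydrogen peroxide, OO
Why: Oxidation of arylboronic esters by hydroperoxide (ate complex, then 1,2-aryl shift from boron to oxygen at the same carbon), run in bicarbonate buffer under argon so that the bromocatechol is not oxidised further to the o-quinone; it places the hydroxyls exactly on C4 and C5.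

**Step 9**
Reactants: 14 3-bromo-4-(2,3-dibromo-4,5-dimethoxybenzyl)-5-(hydroxymethyl)benzene-1,2-diol
Product: 15 3-bromo-5-(bromomethyl)-4-(2,3-dibromo-4,5-dihydroxybenzyl)benzene-1,2-diol
Conditions: BBr3 (8 equiv), CH2Cl2, −78 °C to rt; ice-water, rapid extraction with EtOAc
Reagents that add atoms: boron tribromide, BrB(Br)Br
Why: BBr3 cleavage of the two aryl methyl ethers, which at the same time converts the 4-hydroxybenzyl-type alcohol into its bromide, the usual outcome for this class of bromophenol and here the wanted electrophile; aryl bromides and the diarylmethane are inert.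

**Step 10**
Reactants: 15 3-bromo-5-(bromomethyl)-4-(2,3-dibromo-4,5-dihydroxybenzyl)benzene-1,2-diol (a little more than half of the material)
Product: 16 3-bromo-4-(2,3-dibromo-4,5-dihydroxybenzyl)-5-(hydroxymethyl)benzene-1,2-diol
Conditions: acetone–H2O 1:1 (0.01 M), rt, Ar
Reagents that add atoms: water, O
Why: SN1 hydrolysis through the benzylic cation stabilised by the para hydroxyl (protonated p-quinone methide), with high dilution and a large excess of water so that water outcompetes all phenolic and benzylic nucleophiles.

**Step 11**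
Reactants: 15 3-bromo-5-(bromomethyl)-4-(2,3-dibromo-4,5-dihydroxybenzyl)benzene-1,2-diol; 16 3-bromo-4-(2,3-dibromo-4,5-dihydroxybenzyl)-5-(hydroxymethyl)benzene-1,2-diol
Product: 17 bis[3-bromo-2-(2,3-dibromo-4,5-dihydroxybenzyl)-4,5-dihydroxybenzyl] ether (target)
Conditions: 16 (1.5 equiv, excess recovered), 2,6-di-tert-butylpyridine (1.2 equiv), 4 Å MS, dry MeCN–THF (concentrated in 16), 15 added slowly, rt to 40 °C, Ar
Reagents that add atoms: none
Why: Solvolytic etherification of a 4-hydroxybenzyl bromide by an alcohol (the same cation or p-quinone methide pathway by which such bromides give alkyl ethers in alcohols), in which the primary hydroxyl of 16 is the best neutral nucleophile and the hindered pyridine removes HBr without forming phenoxides, so the ether should persist as the kinetic product.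

**Compound list**
1 | vanillin | COc1cc(C=O)ccc1O | starting material
2 | 5-bromovanillin (3-bromo-4-hydroxy-5-methoxybenzaldehyde) | COc1cc(C=O)cc(Br)c1O | intermediate
3 | 2,3-dibromo-4-hydroxy-5-methoxybenzaldehyde | COc1cc(C=O)c(Br)c(Br)c1O | intermediate
4 | 2,3-dibromo-4,5-dimethoxybenzaldehyde | COc1cc(C=O)c(Br)c(Br)c1OC | intermediate
5 | ethynylmagnesium bromide | C#C[Mg]Br | starting material
6 | rac-1-(2,3-dibromo-4,5-dimethoxyphenyl)prop-2-yn-1-ol | C#CC(O)c1cc(OC)c(OC)c(Br)c1Br | intermediate
7 | rac-3-bromo-1-(2,3-dibromo-4,5-dimethoxyphenyl)prop-2-yn-1-ol | BrC#CC(O)c1cc(OC)c(OC)c(Br)c1Br | intermediate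
8 | propargyl alcohol | OCC#C | starting material
9 | rac-3-bromo-1-(2,3-dibromo-4,5-dimethoxyphenyl)prop-2-ynyl propargyl ether | BrC#CC(OCC#C)c1cc(OC)c(OC)c(Br)c1Br | intermediate
10 | 1,2-bis(pinacolatoboryl)ethyne | CC1(C)OB(C#CB2OC(C)(C)C(C)(C)O2)OC1(C)C | starting material
11 | rac-7-bromo-1-(2,3-dibromo-4,5-dimethoxyphenyl)-5,6-bis(pinacolatoboryl)-1,3-dihydroisobenzofuran | COc1cc(C2OCc3cc(B4OC(C)(C)C(C)(C)O4)c(B4OC(C)(C)C(C)(C)O4)c(Br)c32)c(Br)c(Br)c1OC | intermediate
12 | 3-bromo-2-(2,3-dibromo-4,5-dimethoxybenzyl)-4,5-bis(pinacolatoboryl)benzyl trifluoroacetate | COc1cc(Cc2c(COC(=O)C(F)(F)F)cc(B3OC(C)(C)C(C)(C)O3)c(B3OC(C)(C)C(C)(C)O3)c2Br)c(Br)c(Br)c1OC | intermediate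
13 | [3-bromo-2-(2,3-dibromo-4,5-dimethoxybenzyl)-4,5-bis(pinacolatoboryl)phenyl]methanol | COc1cc(Cc2c(CO)cc(B3OC(C)(C)C(C)(C)O3)c(B3OC(C)(C)C(C)(C)O3)c2Br)c(Br)c(Br)c1OC | intermediate
14 | 3-bromo-4-(2,3-dibromo-4,5-dimethoxybenzyl)-5-(hydroxymethyl)benzene-1,2-diol | COc1cc(Cc2c(CO)cc(O)c(O)c2Br)c(Br)c(Br)c1OC | intermediate
15 | 3-bromo-5-(bromomethyl)-4-(2,3-dibromo-4,5-dihydroxybenzyl)benzene-1,2-diol | Oc1cc(Cc2c(CBr)cc(O)c(O)c2Br)c(Br)c(Br)c1O | intermediate
16 | 3-bromo-4-(2,3-dibromo-4,5-dihydroxybenzyl)-5-(hydroxymethyl)benzene-1,2-diol | Oc1cc(Cc2c(CO)cc(O)c(O)c2Br)c(Br)c(Br)c1O | intermediate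
17 | bis[3-bromo-2-(2,3-dibromo-4,5-dihydroxybenzyl)-4,5-dihydroxybenzyl] ether (achiral) | Oc1cc(Cc2c(COCc3cc(O)c(O)c(Br)c3Cc3cc(O)c(O)c(Br)c3Br)cc(O)c(O)c2Br)c(Br)c(Br)c1O | target

Total step count: 11. Longest linear sequence: 11 steps (1 to 17, since 16 is made from 15).

**Steps most likely to fail**

Step 6. The bulky internal alkyne may insert into the ruthenacycle too slowly. The free terminal alkyne of a second diyne molecule would then intercept the metallacycle and oligomerisation would take over. The alkynyl bromine may also be lost at the metal. The fallback gives up cyclotrimerisation and builds the inner ring from an arene. It sets out from 4 and returns at 15. Bought methyl 3-bromo-4,5-dimethoxybenzoate F1 is magnesiated with TMPMgCl·LiCl (THF, −20 °C) at the C–H between ester and bromine. The arylmagnesium adds to aldehyde 4, and the alkoxide lactonises to rac-4-bromo-3-(2,3-dibromo-4,5-dimethoxyphenyl)-5,6-dimethoxyisobenzofuran-1(3H)-one F2. DIBAL-H (CH2Cl2, −78 to 0 °C) reduces the lactone to rac-{3-bromo-2-[(2,3-dibromo-4,5-dimethoxyphenyl)(hydroxy)methyl]-4,5-dimethoxyphenyl}methanol F3. Et3SiH/TFA (CH2Cl2, 0 °C) removes only the diaryl carbinol oxygen and gives [3-bromo-2-(2,3-dibromo-4,5-dimethoxybenzyl)-4,5-dimethoxyphenyl]methanol F4. BBr3 then cleaves four methyl ethers and gives bromide 15. The drawback is that the C3 versus C6 placement of bromine now depends on the higher acidity of the C–H beside bromine.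

Step 11. The benzylic cation or quinone methide may be captured by phenolic oxygen or by the free ring positions C6 and C6' instead of the benzylic hydroxyl. That would lead to oligomers, and traces of acid could reopen the ether once it has formed. The fallback masks the phenols so that no quinone methide can arise. It sets out from 15 and returns at 17. Acetyl bromide in AcOH (rt to 50 °C) acetylates the four phenols and keeps the benzylic position as bromide, giving 3-bromo-5-(bromomethyl)-4-(2,3-dibromo-4,5-diacetoxybenzyl)-1,2-phenylene diacetate F5. Dry Ag2O (0.6 equiv, CH2Cl2, dark) joins two molecules in the classical silver oxide ether synthesis to the octaacetate of the target F6. Hydrazine hydrate (THF–MeCN, 0 °C, Ar) cleaves the eight aryl acetates without touching the dibenzyl ether and gives 17.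

Step 5. The carbinol next to the dibromo-substituted ring may ionise slowly. Forcing conditions could then allow attack at the bromine-bearing alkyne carbon (Meyer–Schuster-type rearrangement) or symmetrical self-etherification. The fallback forms the ether by SN2 before the bromine is introduced and tells the two alkynes apart with silicon. It sets out from 6 and returns at 9, bypassing 7. Alcohol 6 is alkylated (NaH, 1.05 equiv, THF, 0 °C) with (3-bromoprop-1-yn-1-yl)triisopropylsilane. This gives rac-1-(2,3-dibromo-4,5-dimethoxyphenyl)prop-2-ynyl 3-(triisopropylsilyl)prop-2-ynyl ether F7. NBS/AgNO3 (acetone, rt) brominates only the free terminal alkyne, because the triisopropylsilyl alkyne is inert without fluoride. The product is rac-3-bromo-1-(2,3-dibromo-4,5-dimethoxyphenyl)prop-2-ynyl 3-(triisopropylsilyl)prop-2-ynyl ether F8. TBAF buffered with AcOH (THF, 0 °C) removes the silyl group, with immediate protonation of the carbanion, and gives 9.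

**Further compounds**
F1 | step 6 | methyl 3-bromo-4,5-dimethoxybenzoate (bought) | COC(=O)c1cc(Br)c(OC)c(OC)c1
F2 | step 6 | rac-4-bromo-3-(2,3-dibromo-4,5-dimethoxyphenyl)-5,6-dimethoxyisobenzofuran-1(3H)-one | COc1cc(C2OC(=O)c3cc(OC)c(OC)c(Br)c32)c(Br)c(Br)c1OC
F3 | step 6 | rac-{3-bromo-2-[(2,3-dibromo-4,5-dimethoxyphenyl)(hydroxy)methyl]-4,5-dimethoxyphenyl}methanol | COc1cc(C(O)c2c(CO)cc(OC)c(OC)c2Br)c(Br)c(Br)c1OC
F4 | step 6 | [3-bromo-2-(2,3-dibromo-4,5-dimethoxybenzyl)-4,5-dimethoxyphenyl]methanol | COc1cc(Cc2c(CO)cc(OC)c(OC)c2Br)c(Br)c(Br)c1OC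
F5 | step 11 | 3-bromo-5-(bromomethyl)-4-(2,3-dibromo-4,5-diacetoxybenzyl)-1,2-phenylene diacetate | CC(=O)Oc1cc(Cc2c(CBr)cc(OC(C)=O)c(OC(C)=O)c2Br)c(Br)c(Br)c1OC(C)=O
F6 | step 11 | octaacetate of bis[3-bromo-2-(2,3-dibromo-4,5-dihydroxybenzyl)-4,5-dihydroxybenzyl] ether | CC(=O)Oc1cc(Cc2c(COCc3cc(OC(C)=O)c(OC(C)=O)c(Br)c3Cc3cc(OC(C)=O)c(OC(C)=O)c(Br)c3Br)cc(OC(C)=O)c(OC(C)=O)c2Br)c(Br)c(Br)c1OC(C)=O
F7 | step 5 | rac-1-(2,3-dibromo-4,5-dimethoxyphenyl)prop-2-ynyl 3-(triisopropylsilyl)prop-2-ynyl ether | C#CC(OCC#C[Si](C(C)C)(C(C)C)C(C)C)c1cc(OC)c(OC)c(Br)c1Br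
F8 | step 5 | rac-3-bromo-1-(2,3-dibromo-4,5-dimethoxyphenyl)prop-2-ynyl 3-(triisopropylsilyl)prop-2-ynyl ether | BrC#CC(OCC#C[Si](C(C)C)(C(C)C)C(C)C)c1cc(OC)c(OC)c(Br)c1Br
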